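**Assumptions:** reagents that donate non-hydrogen atoms are numbered as compounds. Step 3 (in situ acylation, rearrangement, esterification of the crude acid) is counted as one telescoped step, and its non-isolated intermediates are not numbered.

## Retrosynthetic overview

1. The enyne C(sp)–C(sp²) bond is cut by Sonogashira coupling: ethynyl-oxolane 15 plus (1E,9E)-1-bromo-10-iododeca-1,9-diene 20, made from 1,9-decadiyne by two hydrozirconation/halogenations.
2. The alkyne comes from the ring CH2OH (oxidation, Ohira–Bestmann). The butanoate chain comes from a ring–CH2CO2Me unit by two-carbon Wittig homologation, and one hydrogenation saturates both the ring and chain alkenes.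
3. Key bond (ring C2–CH2): Ireland–Claisen [3,3] rearrangement of the 3-O-acetate of a furanoid glycal. Suprafacial delivery from the C3–O face places the new chain trans to the C5 substituent.
4. The glycal comes from thymidine. The oxolane ring is bought, not built: C4′ of thymidine is retained and C3′ relays its configuration to C1′.

## Route

**Step 1**
Reactants: 1 thymidine; 2 tert-butyldiphenylsilyl chloride
Product: 3, 5′-O-(tert-butyldiphenylsilyl)thymidine
Conditions: TBDPSCl (1.1 equiv), imidazole, DMF, 0 °C → rt
Reagents that add atoms: TBDPSCl, CC(C)(C)[Si](Cl)(c1ccccc1)c1ccccc1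
Why: Selective silylation of the primary 5′-OH over the secondary 3′-OH with a bulky silyl chloride; no stereocentre is touched.

**Step 2**
Reactants: 3
Product: 4, (2R,3S)-2-{[(tert-butyldiphenylsilyl)oxy]methyl}-2,3-dihydrofuran-3-ol (furanoid glycal)
Conditions: HMDS, (NH4)2SO4 (cat.), reflux; then K2CO3, MeOH, rt
Reagents that add atoms: none
Why: Silylation-promoted elimination of thymine from the 2′-deoxynucleoside gives the 3-O-TMS glycal, and methanolysis frees the 3-OH; both stereocentres are those of thymidine.

**Step 3 (key step)**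
Reactants: 4; 5 acetyl chloride; 6 (trimethylsilyl)diazomethane
Product: 7, methyl 2-[(2R,5S)-5-{[(tert-butyldiphenylsilyl)oxy]methyl}-2,5-dihydrofuran-2-yl]acetate (trans)
Conditions: n-BuLi, then AcCl, THF, −78 °C; LDA, TMSCl, THF–HMPA, −78 °C → rt; aq. work-up, then TMSCHN2, PhMe–MeOH, 0 °C
Reagents that add atoms: acetyl chloride, CC(=O)Cl; TMSCHN2, C[Si](C)(C)C=[N+]=[N-] (ester methyl)
Why: Ireland–Claisen [3,3]-sigmatropic rearrangement of the labile glycal acetate's silyl ketene acetal forms the C2–CH2 bond suprafacially on the face of the departing C3–O bond, which is anti to the CH2OSi group, so C2 is set trans to C5 by the thymidine C3′ centre.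

**Step 4**
Reactants: 7
Product: 8, 2-[(2R,5S)-5-{[(tert-butyldiphenylsilyl)oxy]methyl}-2,5-dihydrofuran-2-yl]acetaldehyde
Conditions: DIBAL-H (1.1 equiv), CH2Cl2, −78 °C; Rochelle salt work-up; used crude
Reagents that add atoms: none
Why: Low-temperature DIBAL half-reduction of a β-alkoxy methyl ester stops at the aldehyde through the chelated tetrahedral intermediate.

**Step 5**
Reactants: 8; 9 methyl (triphenylphosphoranylidene)acetate
Product: 10, methyl (2E)-4-[(2R,5S)-5-{[(tert-butyldiphenylsilyl)oxy]methyl}-2,5-dihydrofuran-2-yl]but-2-enoate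
Conditions: Ph3P=CHCO2Me, CH2Cl2, rt
Reagents that add atoms: ylide 9, COC(=O)C=P(c1ccccc1)(c1ccccc1)c1ccccc1
Why: Wittig olefination with a neutral stabilised ylide adds the last two chain carbons without base-induced β-elimination of the ring oxygen.

**Step 6**
Reactants: 10
Product: 11, methyl 4-[(2R,5S)-5-{[(tert-butyldiphenylsilyl)oxy]methyl}oxolan-2-yl]butanoate
Conditions: H2 (1 atm), PtO2 (or 5% Rh/Al2O3), EtOAc, rt
Reagents that add atoms: none
Why: Catalytic hydrogenation saturates the enoate and the ring alkene in one operation; Pt or Rh is chosen over Pd to avoid allylic C–O hydrogenolysis and double-bond migration, so both stereocentres are kept.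

**Step 7**
Reactants: 11
Product: 12, methyl 4-[(2R,5S)-5-(hydroxymethyl)oxolan-2-yl]butanoate
Conditions: TBAF, AcOH (buffer), THF, 0 °C → rt
Reagents that add atoms: none
Why: Fluoride desilylation; buffering protects the methyl ester.

**Step 8**
Reactants: 12
Product: 13, methyl 4-[(2R,5S)-5-formyloxolan-2-yl]butanoate
Conditions: Dess–Martin periodinane, NaHCO3, CH2Cl2, 0 °C → rt; used crude
Reagents that add atoms: none
Why: Mild, non-basic Dess–Martin oxidation gives the α-alkoxy aldehyde without epimerisation.

**Step 9**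
Reactants: 13; 14 dimethyl (1-diazo-2-oxopropyl)phosphonate (Ohira–Bestmann reagent)
Product: 15, methyl 4-[(2R,5S)-5-ethynyloxolan-2-yl]butanoate
Conditions: K2CO3, MeOH, 0 °C → rt
Reagents that add atoms: Ohira–Bestmann reagent, COP(=O)(OC)C(=[N+]=[N-])C(C)=O (one carbon)
Why: Seyferth–Gilbert/Ohira–Bestmann homologation converts the aldehyde to the terminal alkyne; K2CO3/MeOH is degenerate for a methyl ester and mild enough to keep C5.

**Step 10**
Reactants: 16 1,9-decadiyne (3 equiv, excess recovered); 17 N-bromosuccinimide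
Product: 18, (E)-1-bromodec-1-en-9-yne
Conditions: Cp2Zr(H)Cl (1 equiv), CH2Cl2, rt; then NBS, 0 °C
Reagents that add atoms: NBS, O=C1CCC(=O)N1Br
Why: Syn hydrozirconation of one terminal alkyne and bromination with retention give the (E)-vinyl bromide; excess diyne suppresses double addition.

**Step 11**
Reactants: 18; 19 iodine
Product: 20, (1E,9E)-1-bromo-10-iododeca-1,9-diene
Conditions: Cp2Zr(H)Cl (1.2 equiv), THF, rt; then I2, 0 °C
Reagents that add atoms: iodine, II
Why: A second hydrozirconation/iodination gives the (E)-vinyl iodide; the alkyne reacts far faster with Schwartz reagent than the vinyl bromide.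

**Step 12**
Reactants: 15; 20 (1.2 equiv)
Product: 21, Mutafuran C, methyl 4-[(2R,5S)-5-[(3E,11E)-12-bromododeca-3,11-dien-1-yn-1-yl]oxolan-2-yl]butanoate
Conditions: Pd(PPh3)4 (5 mol%), CuI (10 mol%), i-Pr2NH, THF, rt
Reagents that add atoms: none
Why: Sonogashira coupling occurs chemoselectively at the C–I bond at room temperature with retention of alkene geometry, leaving the (E)-vinyl bromide intact.

## Compound list

1 | thymidine | Cc1cn([C@H]2C[C@H](O)[C@@H](CO)O2)c(=O)[nH]c1=O | starting material
2 | tert-butyldiphenylsilyl chloride | CC(C)(C)[Si](Cl)(c1ccccc1)c1ccccc1 | starting material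
3 | 5′-O-(tert-butyldiphenylsilyl)thymidine | Cc1cn([C@H]2C[C@H](O)[C@@H](CO[Si](c3ccccc3)(c3ccccc3)C(C)(C)C)O2)c(=O)[nH]c1=O | intermediate
4 | (2R,3S)-2-{[(tert-butyldiphenylsilyl)oxy]methyl}-2,3-dihydrofuran-3-ol | O[C@H]1C=CO[C@@H]1CO[Si](c2ccccc2)(c2ccccc2)C(C)(C)C | intermediate
5 | acetyl chloride | CC(=O)Cl | starting material
6 | (trimethylsilyl)diazomethane | C[Si](C)(C)C=[N+]=[N-] | starting material
7 | methyl 2-[(2R,5S)-5-{[(tert-butyldiphenylsilyl)oxy]methyl}-2,5-dihydrofuran-2-yl]acetate | COC(=O)C[C@@H]1C=C[C@@H](CO[Si](c2ccccc2)(c2ccccc2)C(C)(C)C)O1 | intermediate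
8 | 2-[(2R,5S)-5-{[(tert-butyldiphenylsilyl)oxy]methyl}-2,5-dihydrofuran-2-yl]acetaldehyde | O=CC[C@@H]1C=C[C@@H](CO[Si](c2ccccc2)(c2ccccc2)C(C)(C)C)O1 | intermediate
9 | methyl (triphenylphosphoranylidene)acetate | COC(=O)C=P(c1ccccc1)(c1ccccc1)c1ccccc1 | starting material
10 | methyl (2E)-4-[(2R,5S)-5-{[(tert-butyldiphenylsilyl)oxy]methyl}-2,5-dihydrofuran-2-yl]but-2-enoate | COC(=O)/C=C/C[C@@H]1C=C[C@@H](CO[Si](c2ccccc2)(c2ccccc2)C(C)(C)C)O1 | intermediate
11 | methyl 4-[(2R,5S)-5-{[(tert-butyldiphenylsilyl)oxy]methyl}oxolan-2-yl]butanoate | COC(=O)CCC[C@@H]1CC[C@@H](CO[Si](c2ccccc2)(c2ccccc2)C(C)(C)C)O1 | intermediate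
12 | methyl 4-[(2R,5S)-5-(hydroxymethyl)oxolan-2-yl]butanoate | COC(=O)CCC[C@@H]1CC[C@@H](CO)O1 | intermediate
13 | methyl 4-[(2R,5S)-5-formyloxolan-2-yl]butanoate | COC(=O)CCC[C@@H]1CC[C@@H](C=O)O1 | intermediate
14 | dimethyl (1-diazo-2-oxopropyl)phosphonate | COP(=O)(OC)C(=[N+]=[N-])C(C)=O | starting material
15 | methyl 4-[(2R,5S)-5-ethynyloxolan-2-yl]butanoate | COC(=O)CCC[C@@H]1CC[C@@H](C#C)O1 | intermediate
16 | 1,9-decadiyne | C#CCCCCCCC#C | starting material
17 | N-bromosuccinimide | O=C1CCC(=O)N1Br | starting material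
18 | (E)-1-bromodec-1-en-9-yne | Br/C=C/CCCCCCC#C | intermediate
19 | iodine | II | starting material
20 | (1E,9E)-1-bromo-10-iododeca-1,9-diene | Br/C=C/CCCCCC/C=C/I | intermediate
21 | Mutafuran C | COC(=O)CCC[C@@H]1CC[C@@H](C#C/C=C/CCCCCC/C=C/Br)O1 | target

## Step count and risks

Total steps: 12. Longest linear sequence: 10 (steps 1–9, then 12); steps 10–11 are the convergent side-chain branch.

Steps most likely to fail, each with a fallback that changes the approach:

1. **Step 3 (Ireland–Claisen on the furanoid glycal acetate).** The 3-O-acyl glycal can ionise and aromatise to the furan before it rearranges. Fallback: build the trans ring by oxocarbenium C-glycosylation instead. Start from (S)-5-(TBDPS-oxymethyl)-γ-butyrolactone (from L-glutamic acid), convert with DIBAL/Ac2O to the lactol acetate, and add 1-methoxy-1-(trimethylsilyloxy)buta-1,3-diene with BF3·OEt2 (γ-attack, anti to the C5 substituent). Hydrogenation then converges on 11.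

2. **Step 6 (hydrogenation of the 2,5-dihydrofuran).** Allylic C–O hydrogenolysis, or migration of the alkene to the enol ether, would open the ring or scramble C2. Fallback: avoid heterogeneous hydrogenation of the allylic ether. Reduce the ring alkene of 7 with diimide (o-nitrobenzenesulfonyl hydrazide, Et3N), then run DIBAL/Wittig on the saturated ester and reduce the enoate by conjugate hydride delivery (Stryker's reagent or NaBH4–NiCl2).

3. **Step 9 (Ohira–Bestmann on the α-alkoxy aldehyde).** Base may epimerise C5 to the cis isomer or give a poor yield. Fallback: invert the coupling polarity. Convert 13 to the 1,1-dibromoalkene (CBr4, PPh3), eliminate with DBU to the 1-bromoalkyne, and couple it under Pd(0) with the (E)-alkenylzirconocene made from 18 (Cp2Zr(H)Cl, then ZnCl2). This forms the enyne directly and removes the need for 15, 20 and the Sonogashira step.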